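The noon and midnight runs both stop climbing within minutes, and two chemists read them alike: reagent is the limiting reagent, shared between starting material and second substrate, so target and second product together equal the reagent charged.

| setting | noon | autumn | midnight | Friday's | Wednesday's | Thursday's |
|---|---|---|---|---|---|---|
| starting material | 0.14 M | 0.22 M | 0.10 M | 0.10 M | 0.10 M | 0.10 M |
| reagent | 0.050 M | 0.050 M | 0.050 M | 0.0500 M | 0.0500 M | 0.0500 M |
| second substrate | 0.20 M | 0.20 M | 0.40 M | 0.200 M | 0.200 M | 0.200 M |
| free catalyst | 0.10 mM | 0.10 mM | 0.10 mM | 0.10 mM | 0.10 mM | 0.10 mM |
| temperature | 38 °C | 65 °C | 38 °C | 25 °C | 50 °C | 75 °C |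
| remark | run made earlier | run made earlier | run made earlier |  |  |  |
| time |  |  |  | 2.0 h | 2.0 h | 2.0 h |

| run | time / min | target / % |
|---|---|---|
| noon | 4.00 | 18.4 |
| noon | 12.0 | 19.9 |
| noon | 20.0 | 19.7 |
| noon | 30.0 | 19.9 |
| noon | 50.0 | 19.3 |
| autumn | 3.00 | 13.8 |
| autumn | 6.00 | 14.1 |
| autumn | 8.00 | 14.1 |
| autumn | 12.0 | 14.0 |
| midnight | 4.00 | 15.6 |
| midnight | 8.00 | 15.3 |
| midnight | 12.0 | 15.3 |
| midnight | 25.0 | 15.1 |
| midnight | 50.0 | 15.5 |

(readings scatter by 0.3 percentage points)

- the numbers in the tables scatter with a standard deviation of 0.3 percentage points
- steps under discussion: second substrate + reagent + free catalyst -> free catalyst + second product; starting material + free catalyst -> spent catalyst; starting material + reagent + free catalyst -> free catalyst + target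

- the flask that comes out highest in amount of target, in percent of the starting material charged, or "all alike" when all lie within 1.5 percentage points (Friday's / Wednesday's / Thursday's / all alike)
- target at the end, in percent of the starting material charged, Friday's
- target at the end, in percent of the starting material charged, Wednesday's
- target at the end, in percent of the starting material charged, Thursday's

Both steps that use reagent carry reagent and free catalyst in their rates, so these cancel when the two rates are divided. Integrating what remains gives ln(starting material charged / left) = factor × ln(second substrate charged / left). The noon plateau of 19.7% gives a factor of 1.85. The midnight plateau of 15.4% gives 1.84. Their mean is the selectivity factor as read, 1.84.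

The two chemists part over the autumn run, at 65 °C, with its plateau of 14.0%. The first assumes its reagent was used up as well. The factor then reads 1.49, lower than at 38 °C, so in his view cold flasks make more target. The second keeps the factor at 1.84 and gives up the balance instead. Autumn's target and second product then account for 93.0% of its reagent, and in his view that flask stopped early, its free catalyst turned to spent catalyst. One run cannot separate these two readings.

I reckon with the second. For Friday's I start from the share at the start, 24.0%, and each time take the mean of a trial and what factor and balance return for it. That gives 23.3%, then 23.3%. I expect about this for Friday's and Wednesday's, and somewhat less for Thursday's.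

The forecast, which holds with the first chemist that the factor drops with heat “selectivity falls with temperature”, named Friday's highest, at 24.5%, with 22.2% for Wednesday's and 20.1% for Thursday's.

The simulation gives 23.3% for Friday's, 23.3% for Wednesday's and 22.3% for Thursday's, so the answer is all alike.

    second substrate + reagent + free catalyst → free catalyst + second product (k = 14000 L² mol⁻² min⁻¹, Ea = 39.0 kJ mol⁻¹)
    starting material + free catalyst → spent catalyst (k = 0.430 L mol⁻¹ min⁻¹, Ea = 64.0 kJ mol⁻¹)
    starting material + reagent + free catalyst → free catalyst + target (k = 26000 L² mol⁻² min⁻¹, Ea = 39.0 kJ mol⁻¹)
    (constants at 25 °C)

The constants put the factor at 1.86, with equal activation energies. The first chemist's balance keeps the cool end: Friday's ends with 0% of its reagent. Thursday's stands 1 percentage point below Friday's, with 4.6% of its reagent unused and 0% of its free catalyst, which is the second chemist's early stop. Now take Friday's flask with 0.20 M of reagent. The same trials, with 1.84, run 95.9%, 85.1%, 82.2%, 81.4%. That flask gives 81.2% of target, with 40.6% of its second substrate left.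

The data are simulated for an exercise.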